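**Plan**
- Cuts, in retrosynthetic order: the benzyl group on O2' and the methyl group on O8. Then C8–C8a, which unzips ring A to a 4-hydroxycyclobutenone on C5 of a 2-aryl-4-pyranone. Then C4a–C5 (pyranone C5 to carbinol carbon), giving a 5-iodopyranone and dimethyl squarate. Last, C2–C3 and O1–C6 of the pyranone, giving the ring B aldehyde and Danishefsky's diene.
- Enabling feature: each of C5–C8 of ring A bears oxygen, and O5 and O8 are para and flank the vicinal methoxy carbons C6 and C7. The C4a–C8a edge shared with ring C is the enol ether C=C of a 4-pyranone, so the four squarate carbons map onto C5–C8.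
- Forward order: ring B is bought. Ring C is built by hetero-Diels–Alder reaction, iodinated, then dehydrogenated. The squarate is joined at C4a–C5, and ring A closes last by 4π opening and 6π closure.
- Stereochemistry: the target has no stereocentre. Every sp3 centre made on the way is racemic and is erased later. The only stereochemical demand is outward rotation of the hydroxyl group in the ring opening.

Key step: step 6

Remark: monocyclic compounds use pyranone numbering (O1, C2–C6). Bicyclic compounds use flavone numbering (C2–C8a, primes for ring B).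

**Step 1**
Reactants: 1 2-hydroxy-4,5-dimethoxybenzaldehyde
Product: 2 2-(benzyloxy)-4,5-dimethoxybenzaldehyde
Conditions: BnBr, K2CO3, DMF, 60 °C
Reagents that add atoms: benzyl bromide, BrCc1ccccc1
Why: Williamson ether synthesis, in which the phenoxide formed with K2CO3 displaces bromide and the benzyl ether masks the acidic phenol through the organomagnesium step yet can be removed by hydrogenolysis at the end.

**Step 2**
Reactants: 2 2-(benzyloxy)-4,5-dimethoxybenzaldehyde; 3 Danishefsky's diene, (E)-1-methoxy-3-(trimethylsilyloxy)buta-1,3-diene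
Product: 5 rac-2-[2-(benzyloxy)-4,5-dimethoxyphenyl]-2,3-dihydro-4H-pyran-4-one, via silyl enol ether cycloadduct 4 (not isolated)
Conditions: ZnCl2 (20 mol%), THF, rt; then TFA (cat.), CH2Cl2, 0 °C to rt
Reagents that add atoms: none
Why: Lewis acid catalysed hetero-Diels–Alder reaction of an aryl aldehyde with Danishefsky's diene, after which acid expels methanol and the silyl group from 4, while C2 is set without control as a racemate and is erased in step 4.

**Step 3**
Reactants: 5 rac-2-[2-(benzyloxy)-4,5-dimethoxyphenyl]-2,3-dihydro-4H-pyran-4-one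
Product: 6 rac-2-[2-(benzyloxy)-4,5-dimethoxyphenyl]-5-iodo-2,3-dihydro-4H-pyran-4-one
Conditions: I2, pyridine, CH2Cl2, 0 °C to rt
Reagents that add atoms: iodine, [I][I]
Why: α-Iodination of an enone with I2 and pyridine (Johnson-type iodination) should strike C5 alone, since it is the nucleophilic β-carbon of the ring enol ether and the only sp2 C–H next to the carbonyl while C3 is still saturated, and the mild reagent leaves the electron-rich ring B untouched.

**Step 4**
Reactants: 6 rac-2-[2-(benzyloxy)-4,5-dimethoxyphenyl]-5-iodo-2,3-dihydro-4H-pyran-4-one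
Product: 7 2-[2-(benzyloxy)-4,5-dimethoxyphenyl]-5-iodo-4H-pyran-4-one
Conditions: DDQ, 1,4-dioxane, reflux
Reagents that add atoms: none
Why: Quinone dehydrogenation of the flavanone-to-flavone type, in which DDQ takes hydride from C2–H (benzylic to a trialkoxyphenyl ring and α to the ring oxygen), the cation loses a C3 proton to give the fully conjugated pyranone, and the base-free medium avoids retro-oxa-Michael ring opening while aryl benzyl ethers and the alkenyl iodide are tolerated.

**Step 5**
Reactants: 7 2-[2-(benzyloxy)-4,5-dimethoxyphenyl]-5-iodo-4H-pyran-4-one; 8 dimethyl squarate (3,4-dimethoxycyclobut-3-ene-1,2-dione)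
Product: 10 rac-2-[2-(benzyloxy)-4,5-dimethoxyphenyl]-5-(1-hydroxy-2,3-dimethoxy-4-oxocyclobut-2-en-1-yl)-4H-pyran-4-one, via pyranon-5-ylmagnesium chloride 9 (not isolated)
Conditions: iPrMgCl·LiCl, THF, −40 °C; then added to 8, THF, −78 °C; aq NH4Cl, −78 °C to rt
Reagents that add atoms: none
Why: Iodine–magnesium exchange followed by 1,2-addition of the organomagnesium to a squarate carbonyl, where exchange on iodoalkenes flanked by a carbonyl and a β-oxygen (5-iodouracils, 5-iodo-1,3-dioxin-4-ones) is fast at low temperature, related 3-lithioflavones persist at −78 °C, 7 has no enolisable hydrogen, and the carbinol centre forms as a racemate that is consumed in step 6.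

**Step 6**
Reactants: 10 rac-2-[2-(benzyloxy)-4,5-dimethoxyphenyl]-5-(1-hydroxy-2,3-dimethoxy-4-oxocyclobut-2-en-1-yl)-4H-pyran-4-one
Product: 13 2-[2-(benzyloxy)-4,5-dimethoxyphenyl]-5,8-dihydroxy-6,7-dimethoxy-4H-chromen-4-one, via (Z)-dienylketene 11 (not isolated), via 8a-H cyclohexadienone 12 (not isolated)
Conditions: degassed p-xylene, reflux (138 °C), Ar
Reagents that add atoms: none
Why: Heating cleaves the bond between the carbinol carbon and the ring carbonyl in a conrotatory 4π opening, and since the donor hydroxyl turns outward, the pyranonyl group is left on the ketene side of (Z)-dienylketene 11. Ring A then closes by a thermal disrotatory 6π electrocyclisation running over the ketene C=C, the enol C=C and the pyranone C5=C6 bond, which joins the ketene carbon to pyranone C6 (C8–C8a of the flavone) and gives the six-membered dienone 12. Shift of the C8a hydrogen to the C8 oxygen aromatises 12 to hydroquinone 13 and makes the sequence irreversible. The closest known reaction type is the Moore rearrangement of 4-aryl-, 4-heteroaryl- and 4-alkenyl-4-hydroxycyclobutenones, and the weakly delocalised enol ether C=C of a 4-pyranone lies between the alkenyl and heteroaryl cases. The only new stereocentre, C8a of 12, forms as a racemate without control and vanishes on enolisation, so 13 is achiral. The step needs outward torquoselectivity, secured by the oxygen lone pairs of the hydroxyl, and a single site of closure, secured because the only neighbour of pyranone C5 bearing hydrogen is C6 (the other is carbonyl carbon C4) and because the O–H···O=C4 hydrogen bond in 11 holds the rotamer that points C6 at the ketene; air is excluded to keep the hydroquinone oxidation level.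

**Step 7**
Reactants: 13 2-[2-(benzyloxy)-4,5-dimethoxyphenyl]-5,8-dihydroxy-6,7-dimethoxy-4H-chromen-4-one
Product: 14 2-[2-(benzyloxy)-4,5-dimethoxyphenyl]-5-hydroxy-6,7,8-trimethoxy-4H-chromen-4-one
Conditions: MeI (1.05 equiv), K2CO3, acetone, Ar, rt to 40 °C
Reagents that add atoms: iodomethane, IC
Why: Chemoselective Williamson-type O-methylation, the classical partial methylation of 5,8-dihydroxyflavones, in which the 5-OH is tied to the C4 carbonyl by a strong hydrogen bond and stays un-ionised under K2CO3, so one equivalent of MeI should alkylate only the free 8-phenoxide while argon keeps the hydroquinone from oxidising.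

**Step 8**
Reactants: 14 2-[2-(benzyloxy)-4,5-dimethoxyphenyl]-5-hydroxy-6,7,8-trimethoxy-4H-chromen-4-one
Product: 15 agehoustin F, 5-hydroxy-2-(2-hydroxy-4,5-dimethoxyphenyl)-6,7,8-trimethoxy-4H-chromen-4-one
Conditions: H2 (1 atm), Pd/C (10 wt%), EtOAc–MeOH, rt
Reagents that add atoms: none
Why: Catalytic hydrogenolysis of an aryl benzyl ether over Pd/C at one atmosphere, conditions under which the conjugated C2=C3 bond of flavones, the methyl ethers and the chelated phenol are left alone.

**Compound list**
1 | 2-hydroxy-4,5-dimethoxybenzaldehyde | COc1cc(O)c(C=O)cc1OC | starting material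
2 | 2-(benzyloxy)-4,5-dimethoxybenzaldehyde | COc1cc(OCc2ccccc2)c(C=O)cc1OC | intermediate
3 | Danishefsky's diene, (E)-1-methoxy-3-(trimethylsilyloxy)buta-1,3-diene | CO/C=C/C(=C)O[Si](C)(C)C | starting material
4 | 2-[2-(benzyloxy)-4,5-dimethoxyphenyl]-6-methoxy-4-(trimethylsilyloxy)-3,6-dihydro-2H-pyran (racemic, mixture of diastereomers, not isolated) | COC1C=C(O[Si](C)(C)C)CC(O1)c2cc(OC)c(OC)cc2OCc3ccccc3 | intermediate
5 | rac-2-[2-(benzyloxy)-4,5-dimethoxyphenyl]-2,3-dihydro-4H-pyran-4-one | O=C1C=COC(C1)c2cc(OC)c(OC)cc2OCc3ccccc3 | intermediate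
6 | rac-2-[2-(benzyloxy)-4,5-dimethoxyphenyl]-5-iodo-2,3-dihydro-4H-pyran-4-one | O=C1C(I)=COC(C1)c2cc(OC)c(OC)cc2OCc3ccccc3 | intermediate
7 | 2-[2-(benzyloxy)-4,5-dimethoxyphenyl]-5-iodo-4H-pyran-4-one | O=c1cc(-c2cc(OC)c(OC)cc2OCc3ccccc3)occ1I | intermediate
8 | dimethyl squarate | COC1=C(OC)C(=O)C1=O | starting material
9 | {6-[2-(benzyloxy)-4,5-dimethoxyphenyl]-4-oxo-4H-pyran-3-yl}magnesium chloride, LiCl complex (not isolated) | O=c1cc(-c2cc(OC)c(OC)cc2OCc3ccccc3)occ1[Mg]Cl | intermediate
10 | rac-2-[2-(benzyloxy)-4,5-dimethoxyphenyl]-5-(1-hydroxy-2,3-dimethoxy-4-oxocyclobut-2-en-1-yl)-4H-pyran-4-one | COC1=C(OC)C(O)(c2coc(-c3cc(OC)c(OC)cc3OCc4ccccc4)cc2=O)C1=O | intermediate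
11 | (Z)-4-{6-[2-(benzyloxy)-4,5-dimethoxyphenyl]-4-oxo-4H-pyran-3-yl}-4-hydroxy-2,3-dimethoxybuta-1,3-dien-1-one, the dienylketene (not isolated) | O=C=C(OC)/C(OC)=C(/O)c1coc(-c2cc(OC)c(OC)cc2OCc3ccccc3)cc1=O | intermediate
12 | rac-2-[2-(benzyloxy)-4,5-dimethoxyphenyl]-5-hydroxy-6,7-dimethoxy-8aH-chromene-4,8-dione (not isolated) | COC1=C(OC)C(=O)C2OC(=CC(=O)C2=C1O)c3cc(OC)c(OC)cc3OCc4ccccc4 | intermediate
13 | 2-[2-(benzyloxy)-4,5-dimethoxyphenyl]-5,8-dihydroxy-6,7-dimethoxy-4H-chromen-4-one | COc1cc(OCc2ccccc2)c(-c2cc(=O)c3c(O)c(OC)c(OC)c(O)c3o2)cc1OC | intermediate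
14 | 2-[2-(benzyloxy)-4,5-dimethoxyphenyl]-5-hydroxy-6,7,8-trimethoxy-4H-chromen-4-one | COc1cc(OCc2ccccc2)c(-c2cc(=O)c3c(O)c(OC)c(OC)c(OC)c3o2)cc1OC | intermediate
15 | agehoustin F | COc1cc(O)c(-c2cc(=O)c3c(O)c(OC)c(OC)c(OC)c3o2)cc1OC | target

**Total step count:** 8. **Longest linear sequence:** 8 steps (1 to 15).

**Steps most likely to fail**

Step 5. Three things may go wrong. The magnesiated pyranone may fragment by anti-elimination of the ring oxygen. iPrMgCl may add to the pyranone before the exchange is complete. The chelate-stabilised carbanion may add too slowly to the squarate carbonyl.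

The fallback sets out from 7 and comes back at 10. It replaces the polar carbon–magnesium bond with a covalent carbon–zinc bond made by oxidative insertion instead of exchange. Zinc dust with LiCl in THF at 25 °C should insert into the carbon–iodine bond of 7, which the neighbouring carbonyl activates. This gives {6-[2-(benzyloxy)-4,5-dimethoxyphenyl]-4-oxo-4H-pyran-3-yl}zinc iodide F1. Chromones zincated next to the carbonyl are known to persist at room temperature without ring opening. F1 is then combined with 8 in the presence of MgCl2, which promotes 1,2-addition of aryl- and alkenylzinc halides to reactive ketones, and aqueous NH4Cl releases 10.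

Step 6. Closure onto the electron-poor C6 terminus may be slow. That would let the ketene be diverted, for example by lactonisation with the free hydroxyl after some inward rotation. The electron-rich hydroquinone may also be lost to aerial oxidation during isolation.

The fallback sets out from 10 and comes back at 14. It differentiates the two para oxygens before ring A exists, instead of relying on chelation afterwards.
- Silylation of the tertiary alcohol (TBSOTf, 2,6-lutidine, CH2Cl2, 0 °C) gives rac-2-[2-(benzyloxy)-4,5-dimethoxyphenyl]-5-{1-[(tert-butyldimethylsilyl)oxy]-2,3-dimethoxy-4-oxocyclobut-2-en-1-yl}-4H-pyran-4-one F2. It cannot lactonise, so any unproductive ring opening simply reverts.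
- Thermolysis in refluxing p-xylene should give the oxidation-resistant mono-protected hydroquinone 2-[2-(benzyloxy)-4,5-dimethoxyphenyl]-5-[(tert-butyldimethylsilyl)oxy]-8-hydroxy-6,7-dimethoxy-4H-chromen-4-one F3.
- Its only free phenol is methylated (MeI, K2CO3, acetone) to 2-[2-(benzyloxy)-4,5-dimethoxyphenyl]-5-[(tert-butyldimethylsilyl)oxy]-6,7,8-trimethoxy-4H-chromen-4-one F4.
- Bu4NF buffered with AcOH in THF at 0 °C removes the silyl group to give 14.

Step 4. Hydride abstraction from the electron-poor iodoenone may stall. Alternatively, the oxidant may attack ring B or its benzyl ether through charge transfer.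

The fallback sets out from 2 and comes back at 7. It sets the oxidation level on an open chain, so no heterocycle has to be dehydrogenated.
- Commercial (E)-4-methoxybut-3-en-2-one is iodinated with I2 and pyridine to (Z)-3-iodo-4-methoxybut-3-en-2-one F5.
- Deprotonation with LiN(SiMe3)2 in THF at −78 °C and aldol addition to 2 gives rac-(Z)-5-[2-(benzyloxy)-4,5-dimethoxyphenyl]-5-hydroxy-2-iodo-1-methoxypent-1-en-3-one F6.
- Dess–Martin periodinane in CH2Cl2 oxidises the benzylic alcohol to (Z)-1-[2-(benzyloxy)-4,5-dimethoxyphenyl]-4-iodo-5-methoxypent-4-ene-1,3-dione F7.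
- Catalytic TFA in CH2Cl2 closes the enol oxygen onto the methoxy-bearing carbon with loss of methanol. This is the established cyclisation of 5-methoxypent-4-ene-1,3-diones to 4-pyranones, and it delivers 7 with the iodine already at C5.

**Further compounds**
F1 | step 5 | {6-[2-(benzyloxy)-4,5-dimethoxyphenyl]-4-oxo-4H-pyran-3-yl}zinc iodide | O=c1cc(-c2cc(OC)c(OC)cc2OCc3ccccc3)occ1[Zn]I
F2 | step 6 | rac-2-[2-(benzyloxy)-4,5-dimethoxyphenyl]-5-{1-[(tert-butyldimethylsilyl)oxy]-2,3-dimethoxy-4-oxocyclobut-2-en-1-yl}-4H-pyran-4-one | COC1=C(OC)C(O[Si](C)(C)C(C)(C)C)(c2coc(-c3cc(OC)c(OC)cc3OCc4ccccc4)cc2=O)C1=O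
F3 | step 6 | 2-[2-(benzyloxy)-4,5-dimethoxyphenyl]-5-[(tert-butyldimethylsilyl)oxy]-8-hydroxy-6,7-dimethoxy-4H-chromen-4-one | COc1cc(OCc2ccccc2)c(-c2cc(=O)c3c(O[Si](C)(C)C(C)(C)C)c(OC)c(OC)c(O)c3o2)cc1OC
F4 | step 6 | 2-[2-(benzyloxy)-4,5-dimethoxyphenyl]-5-[(tert-butyldimethylsilyl)oxy]-6,7,8-trimethoxy-4H-chromen-4-one | COc1cc(OCc2ccccc2)c(-c2cc(=O)c3c(O[Si](C)(C)C(C)(C)C)c(OC)c(OC)c(OC)c3o2)cc1OC
F5 | step 4 | (Z)-3-iodo-4-methoxybut-3-en-2-one | CO/C=C(\I)C(C)=O
F6 | step 4 | rac-(Z)-5-[2-(benzyloxy)-4,5-dimethoxyphenyl]-5-hydroxy-2-iodo-1-methoxypent-1-en-3-one | CO/C=C(\I)C(=O)CC(O)c1cc(OC)c(OC)cc1OCc2ccccc2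
F7 | step 4 | (Z)-1-[2-(benzyloxy)-4,5-dimethoxyphenyl]-4-iodo-5-methoxypent-4-ene-1,3-dione | CO/C=C(\I)C(=O)CC(=O)c1cc(OC)c(OC)cc1OCc2ccccc2
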